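Monday's flask slows too soon.

| setting | Monday's | Tuesday's | Thursday's | Saturday's | Friday's |
|---|---|---|---|---|---|
| starting material | 0.600 M | 0.360 M | 0.600 M | 1.80 M | 0.300 M |
| partner | 0.600 M | 0.360 M | 0.600 M | 0.600 M | 0.300 M |
| target |  |  | 0.300 M |  |  |
| time |  |  |  |  | 3.9 h |

| Monday's run: time / h | Monday's run: [starting material] / M | Tuesday's run: time / h | Tuesday's run: [starting material] / M | Thursday's run: time / h | Thursday's run: [starting material] / M | Saturday's run: time / h | Saturday's run: [starting material] / M |
|---|---|---|---|---|---|---|---|
| 0.16 | 0.5625 | 0.16 | 0.3458 | 0.16 | 0.5644 | 0.16 | 1.6982 |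
| 0.25 | 0.5459 | 0.25 | 0.3388 | 0.25 | 0.5497 | 0.25 | 1.6540 |
| 0.39 | 0.5231 | 0.39 | 0.3315 | 0.39 | 0.5261 | 0.39 | 1.5940 |
| 0.62 | 0.4946 | 0.62 | 0.3190 | 0.62 | 0.4944 | 0.62 | 1.5294 |
| 0.98 | 0.4550 | 0.98 | 0.2968 | 0.98 | 0.4611 | 0.98 | 1.4631 |
| 1.6 | 0.4224 | 1.6 | 0.2841 | 1.6 | 0.4237 | 1.6 | 1.4006 |
| 2.5 | 0.3911 | 2.5 | 0.2631 | 2.5 | 0.3963 | 2.5 | 1.3518 |
| 3.9 | 0.3679 | 3.9 | 0.2480 | 3.9 | 0.3708 | 3.9 | 1.3085 |

(readings scatter by 0.002 M)

- Overall: starting material + partner -> target.
- Constant volume, constant temperature.
- "The second partner" is partner.
- An order is taken over about fifteen percent of the charge, up and down.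

- reaction order in [starting material] at the outset, round the charge of the Monday's run, defined at two percent of the starting material turned into target (one fixed amount of target, the same in the runs compared)
- reaction order in [partner] at the outset, round the charge of the Monday's run, defined at two percent of the starting material turned into target
- starting material in the Friday's run at 3.9 h, as a share of the starting material charged

Two chemists read these runs. Both count turnovers. For a flask with equal charges of starting material, S, and partner, R, call the reach, E, the reciprocal of [S] now less the reciprocal of its charge. It is the molecules turned per molecule left, divided by the charge. Under the plain law, rate = k[S][R] with k constant (second-order kinetics), E grows as kt.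

At 0.16 h the reach reads 0.111 L mol⁻¹ in Monday's flask and 0.114 L mol⁻¹ in Tuesday's, although the charges differ. The first chemist therefore keeps the plain law. Tuesday's first reading gives a pace, E/t, of 0.713 L mol⁻¹ h⁻¹, and carried to 3.9 h this leaves 54.5% of the starting material in Friday's flask.

The second chemist holds that the reaction has a clock. Tuesday's flask, charged closer to Friday's 0.300 M than Monday's is, has a reach at 3.9 h of 1.25 L mol⁻¹, which is less than the 2.78 L mol⁻¹ the plain law asks. Monday's reach at that time is 1.05 L mol⁻¹. My own reckoning adds Tuesday's reach unchanged to the reciprocal of Friday's charge, which leaves 72.7%.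

The forecast sides with the clock but differs from my figure. It notes that “the decay seems somewhat faster at higher partner”, extends the reach to 1.32, and gives 71.7%, with orders 1 in starting material and 1 in partner.

The flask gives orders of 1.1 in starting material and 1.1 in partner, and 72.5% left in Friday's flask, beside the first chemist's 54.5% and the forecast's 71.7%, which stands within its margin. Friday's reach is 1.27 L mol⁻¹, beside Tuesday's 1.25 L mol⁻¹. Thursday's flask has Monday's charges plus 0.300 M of target; Monday's reach gives 0.368 M for it at 3.9 h, and the reading in Thursday's flask is 0.3708 M. The plain law stays close in Tuesday's early readings, with a pace of 0.695 L mol⁻¹ h⁻¹ at 0.25 h beside 0.713 L mol⁻¹ h⁻¹ at 0.16 h, and the pace over the whole 3.9 h of Tuesday's flask is 0.321 L mol⁻¹ h⁻¹.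

    starting material + partner → target (0.6516 L mol⁻¹ h⁻¹)
    target + partner → side product (0.09216 L mol⁻¹ h⁻¹)
    partner → lost reagent (0.6084 h⁻¹)
    starting material → decomposed substrate (0.02164 h⁻¹)

At Friday's charge, each partner molecule was lost on its own 3.11 times as fast as it met starting material at the outset, with a half-life for that loss of 1.14 h. Throughout the 3.9 h of Friday's flask, starting material also went to decomposed substrate, a first-order step worth 0.0844 in the natural logarithm of [S].

The data are calculated from invented constants, noise included.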